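Readings and results were generated by integration with constants of no real substance; the scatter is artificial.

You asked for a quick number, and my answer starts from a curve that is slow to move with the charge: counted in percent of the charge, ring rises and falls at nearly the same pace in north and south, although south holds 1.47 times the substrate. At 0.625 d the runs read 23.6% and 22.9%, and at 1.25 d they read 11.9% and 13.2%.

| flask | substrate | remark | time |
|---|---|---|---|
| north | 0.75 M | run made earlier |  |
| south | 1.1 M | run made earlier |  |
| flask | 1.5 M |  | 6.0 d |

| north: time / d | north: ring / % | south: time / d | south: ring / % |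
|---|---|---|---|
| 0.125 | 14.4 | 0.125 | 11.0 |
| 0.208 | 20.0 | 0.208 | 16.6 |
| 0.333 | 23.2 | 0.333 | 24.7 |
| 0.625 | 23.6 | 0.625 | 22.9 |
| 1.25 | 11.9 | 1.25 | 13.2 |
| 2.08 | 2.9 | 2.08 | 4.0 |
| 4.00 | 0.2 | 4.00 | 1.7 |

(scatter of a reading: 1 percentage point)

- when, up to 6.0 d, the flask holds most ring
- the amount of ring, in percent of the substrate charged, at that time

- a reading or a percentage of ring counts all its forms, free or not

So I freeze the percent curve against charge, as a first-order sequence would behave, and carry one number: the frozen peak h, the mean of the highest reading of each run, 24.1%, with a scatter of 0.71 percentage points. For the time, north stands nearly level at 0.333 d and 0.625 d, reading 23.2% and 23.6%, so I put its top at their midpoint, 0.479 d. For your flask I commit to h at that time.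

Your forecast says 25% at 0.55 d, later than my midpoint, since it expects “the same shape stretched slightly”.

The flask gives 23.5% at 0.469 d.

    substrate → ring (k = 9.63 × 10⁻⁴ min⁻¹)
    2 substrate → open dimer (k = 7.65 × 10⁻⁵ L mol⁻¹ min⁻¹)
    substrate ⇌ dormant form (K = 18.0, k = 4.48 × 10⁻⁴ min⁻¹)
    crystals ⇌ ring, rate k4*(cs4 - [ring]) while solid is left; crystals form when [ring] > cs4 (solubility = 0.700 M, k = 0.315 min⁻¹)
    ring → over-reaction product (k = 0.00144 min⁻¹)

The flask's peak comes earlier than the forecast's time, and even slightly before my midpoint, so the stretch does not appear. Its height stands 0.60 points under h. A neighbour flask tests the frozen peak further down: it is charged with 0.60 M of substrate, less than either run, with the time and all else held. The same reckoning again gives h, 24.1%, and that neighbour flask reaches 24.3%.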